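The synthesis rests on disconnecting the γ-lactone (ring B: O–C12–C11–C7–C8) at C11–C12 and C12–O, leaving a cyclohexane (ring A, C5–C10) that already carries all six stereocentres. One palladium-catalysed cyclocarbonylation stitches CO between the equatorial C8 hydroxyl and the equatorial C7 ethynyl group, closing ring B and creating the exocyclic C11=C13 methylene without base. The step exploits the trans-diequatorial, homopropargylic C8–OH/C7–C≡CH pair on ring A. Its precursor is the 8α,9α-diol bearing the 7β-ethynyl group, a silylated 6β-oxygen and the silylated C15 alcohol; ring A comes from an Ireland–Claisen rearrangement, a Fráter–Seebach hydroxymethylation and a SmI2 pinacol closure.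

Key step: step 19

Conventions, design remarks and assumption
- Elemane numbering is used. Ring A is the cyclohexane C5–C10. C10 carries the methyl C14 and the vinyl group C1=C2. C5 carries C4 (C3 methylene, C15). C7 carries C11 (C13 methylene, C12 carbonyl).
- β is the face of ring A that carries C14, α the opposite face. In the chair used in the arguments C14, O6 and O9 are axial and the C5, C7 and C8 substituents are equatorial.
- TBSO = tert-butyldimethylsilyloxy, TESO = triethylsilyloxy, PivO = 2,2-dimethylpropanoyloxy.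
- The carbonylation substrate contains two alkenes (C1=C2 and C3=C4); the angelate alkene is introduced only afterwards.
- O6 is homopropargylic and cis to the ethynyl group, so it stays silylated through the key step. The axial 9α-hydroxyl is trans-1,3 to the alkyne, cannot lactonise and is left free, which avoids a selective silylation of the more hindered hydroxyl of the diol.
- The acetate is added last because it would not survive the hydride and K2CO3/MeOH steps.
- Assumption: the (4R,5R)-diazaborolidine of step 8 is taken to give the (2S,3S) acid by analogy with simpler allyl esters; if the sense is opposite, the (4S,5S) reagent is used with no other change.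

Step 1
Reactants: 1 3-methylbut-2-en-1-yl acetate (prenyl acetate)
Product: 2 (2E)-4-hydroxy-3-methylbut-2-en-1-yl acetate
Conditions: SeO2 (0.3 equiv), tBuOOH (2 equiv), CH2Cl2, rt
Reagents that add atoms: tert-butyl hydroperoxide, CC(C)(C)OO (oxygen carried by catalytic selenium dioxide, O=[Se]=O)
Why: Allylic oxidation by an ene reaction and [2,3]-sigmatropic shift with SeO2 is known to hydroxylate the (E)-methyl group of prenyl-type alkenes, which fixes the (E)-geometry needed for the later chair transition state.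

Step 2
Reactants: 2 (2E)-4-hydroxy-3-methylbut-2-en-1-yl acetate
Product: 3 (2E)-4-acetoxy-2-methylbut-2-en-1-yl 2,2-dimethylpropanoate
Conditions: PivCl, pyridine, DMAP (cat.), CH2Cl2, 0 °C → rt
Reagents that add atoms: pivaloyl chloride, CC(C)(C)C(=O)Cl
Why: Acylation of the free primary allylic alcohol gives a pivalate that tolerates the later enolate chemistry and is removed reductively together with the C8 ester.

Step 3
Reactants: 3 (2E)-4-acetoxy-2-methylbut-2-en-1-yl 2,2-dimethylpropanoate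
Product: 4 (2E)-4-hydroxy-2-methylbut-2-en-1-yl 2,2-dimethylpropanoate
Conditions: K2CO3 (0.2 equiv), MeOH, 0 °C
Reagents that add atoms: none
Why: Base-catalysed transesterification should remove the unhindered acetate much faster than the pivalate, exposing the hydroxyl that will carry the rearranging ester.

Step 4
Reactants: 5 4-methoxy-2-methylidene-4-oxobutanoic acid (4-methyl hydrogen itaconate)
Product: 7 methyl 3-(hydroxymethyl)but-3-enoate, via isobutyl carbonic mixed anhydride 6 (not isolated)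
Conditions: iBuOCOCl, N-methylmorpholine, THF, −15 °C; then NaBH4, H2O, −15 → 0 °C
Reagents that add atoms: none
Why: Mixed-anhydride activation followed by borohydride reduction converts the free acrylic acid into the allylic alcohol (future C15) while leaving the methyl ester and the alkene untouched.

Step 5
Reactants: 7 methyl 3-(hydroxymethyl)but-3-enoate
Product: 8 methyl 3-[(TBSO)methyl]but-3-enoate
Conditions: TBSCl, imidazole, DMF, 0 °C
Reagents that add atoms: tert-butyldimethylsilyl chloride, CC(C)(C)[Si](C)(C)Cl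
Why: Silylation of the primary allylic alcohol blocks lactonisation and gives an ether that should last until the final desilylation.

Step 6
Reactants: 8 methyl 3-[(TBSO)methyl]but-3-enoate
Product: 9 3-[(TBSO)methyl]but-3-enoic acid
Conditions: LiOH, THF/H2O, 0 °C; then cold dilute HCl to pH 4
Reagents that add atoms: lithium hydroxide, [Li+].[OH-]
Why: Saponification at 0 °C should hydrolyse the methyl ester faster than the β,γ-alkene can migrate into conjugation, and the silyl ether is stable to hydroxide.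

Step 7
Reactants: 9 3-[(TBSO)methyl]but-3-enoic acid; 4 (2E)-4-hydroxy-2-methylbut-2-en-1-yl 2,2-dimethylpropanoate
Product: 10 (2E)-3-methyl-4-(PivO)but-2-en-1-yl 3-[(TBSO)methyl]but-3-enoate
Conditions: DCC, DMAP (5 mol %), CH2Cl2, −10 °C → rt
Reagents that add atoms: none
Why: Steglich esterification joins the two fragments under neutral conditions, the low DMAP loading and temperature limiting isomerisation of the β,γ-unsaturated acyl donor.

Step 8
Reactants: 10 (2E)-3-methyl-4-(PivO)but-2-en-1-yl 3-[(TBSO)methyl]but-3-enoate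
Product: 12 (2S,3S)-2-[3-(TBSO)prop-1-en-2-yl]-3-methyl-3-[(PivO)methyl]pent-4-enoic acid, via boron ketene acetal 11 (not isolated)
Conditions: (4R,5R)-2-bromo-1,3-bis{[3,5-bis(trifluoromethyl)phenyl]sulfonyl}-4,5-diphenyl-1,3,2-diazaborolidine (1.2 equiv), Et3N, toluene/hexane, −78 °C; then −20 → 4 °C; aqueous work-up
Reagents that add atoms: none
Why: An enantioselective Ireland–Claisen rearrangement of the E(O)-boron dienolate through a chair transition state with the (E)-allyl unit should set C5 and C10 together (C4 branch and C9 anti, as in the elemanes), the C2-symmetric diazaborolidine choosing the enantiotopic face.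

Step 9
Reactants: 12 (2S,3S)-2-[3-(TBSO)prop-1-en-2-yl]-3-methyl-3-[(PivO)methyl]pent-4-enoic acid; 13 potassium 3-methoxy-3-oxopropanoate
Product: 16 methyl (4S,5S)-4-[3-(TBSO)prop-1-en-2-yl]-5-methyl-3-oxo-5-[(PivO)methyl]hept-6-enoate, via acyl imidazolide 14 (not isolated), via acylmalonic half-ester 15 (not isolated)
Conditions: CDI, THF, rt; then KO2CCH2CO2Me (13), MgCl2, Et3N, THF, rt → 40 °C; cold dilute HCl
Reagents that add atoms: potassium 3-methoxy-3-oxopropanoate (compound 13), COC(=O)CC(=O)[O-].[K+]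
Why: Masamune–Brooks homologation (C-acylation of the magnesium malonate half-ester by the acyl imidazolide, then decarboxylation) is a neutral route to the β-keto ester that should spare the epimerisable, doubly activated C5–H.

Step 10
Reactants: 16 methyl (4S,5S)-4-[3-(TBSO)prop-1-en-2-yl]-5-methyl-3-oxo-5-[(PivO)methyl]hept-6-enoate
Product: 17 methyl (3R,4S,5S)-3-hydroxy-4-[3-(TBSO)prop-1-en-2-yl]-5-methyl-5-[(PivO)methyl]hept-6-enoate
Conditions: NaBH4, MeOH, −40 °C
Reagents that add atoms: none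
Why: Felkin–Anh-controlled hydride reduction, with attack anti to the tertiary-alkyl C10 group and the C4 alkenyl branch inside, should give the C6 carbinol anti to that branch, which is the 6β-oxygen of the target.

Step 11
Reactants: 17 methyl (3R,4S,5S)-3-hydroxy-4-[3-(TBSO)prop-1-en-2-yl]-5-methyl-5-[(PivO)methyl]hept-6-enoate
Product: 19 methyl (2S,3S,4S,5S)-3-hydroxy-2-(hydroxymethyl)-4-[3-(TBSO)prop-1-en-2-yl]-5-methyl-5-[(PivO)methyl]hept-6-enoate, via dilithium alkoxide enolate 18 (not isolated)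
Conditions: LiN(iPr)2 (2.3 equiv), THF, −78 → −20 °C; then CH2O (gas, from cracked paraformaldehyde), −78 → −40 °C; aq. NH4Cl
Reagents that add atoms: formaldehyde, C=O
Why: Fráter–Seebach hydroxymethylation of the chelated dianion brings the electrophile in anti to the bulky C6 substituent, so C11 should end up anti to the C6 oxygen (7β in the ring).

Step 12
Reactants: 19 methyl (2S,3S,4S,5S)-3-hydroxy-2-(hydroxymethyl)-4-[3-(TBSO)prop-1-en-2-yl]-5-methyl-5-[(PivO)methyl]hept-6-enoate
Product: 20 methyl (2S,3S,4S,5S)-3-(TESO)-2-[(TESO)methyl]-4-[3-(TBSO)prop-1-en-2-yl]-5-methyl-5-[(PivO)methyl]hept-6-enoate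
Conditions: TESOTf (2.6 equiv), 2,6-lutidine, CH2Cl2, −78 → 0 °C
Reagents that add atoms: triethylsilyl trifluoromethanesulfonate, CC[Si](CC)(CC)OS(=O)(=O)C(F)(F)F
Why: Exhaustive silylation with the silyl triflate caps both the hindered C6 hydroxyl and the primary C11 hydroxyl, which can later be told apart by their very different rates of acidic solvolysis.

Step 13
Reactants: 20 methyl (2S,3S,4S,5S)-3-(TESO)-2-[(TESO)methyl]-4-[3-(TBSO)prop-1-en-2-yl]-5-methyl-5-[(PivO)methyl]hept-6-enoate
Product: 21 (2S,3S,4S,5S)-5-(hydroxymethyl)-5-methyl-3-(TESO)-2-[(TESO)methyl]-4-[3-(TBSO)prop-1-en-2-yl]hept-6-en-1-ol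
Conditions: iBu2AlH (7 equiv), CH2Cl2, −78 → 0 °C
Reagents that add atoms: none
Why: Hydride reduction cleaves the methyl ester to the C8 carbinol and the pivalate to the C9 carbinol in one operation without touching silyl ethers or alkenes.

Step 14
Reactants: 21 (2S,3S,4S,5S)-5-(hydroxymethyl)-5-methyl-3-(TESO)-2-[(TESO)methyl]-4-[3-(TBSO)prop-1-en-2-yl]hept-6-en-1-ol
Product: 22 (2S,3S,4S,5S)-2-ethenyl-2-methyl-4-(TESO)-5-[(TESO)methyl]-3-[3-(TBSO)prop-1-en-2-yl]hexanedial
Conditions: Dess–Martin periodinane (2.6 equiv), CH2Cl2, 0 °C → rt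
Reagents that add atoms: none
Why: Dess–Martin oxidation converts both primary alcohols to aldehydes under base-free conditions, which should prevent β-elimination or epimerisation at C7.

Step 15
Reactants: 22 (2S,3S,4S,5S)-2-ethenyl-2-methyl-4-(TESO)-5-[(TESO)methyl]-3-[3-(TBSO)prop-1-en-2-yl]hexanedial
Product: 23 10α-ethenyl-10β-methyl-5β-[3-(TBSO)prop-1-en-2-yl]-6β-(TESO)-7β-[(TESO)methyl]cyclohexane-8α,9α-diol
Conditions: SmI2 (3 equiv), THF, −78 → 0 °C; aq. NaHCO3
Reagents that add atoms: none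
Why: Intramolecular pinacol coupling of the 1,6-dialdehyde through a samarium-bridged ketyl–aldehyde chair (C5 and C7 branches equatorial) should give the cis-diol with O8 equatorial, trans to the C7 branch, and O9 axial, the other cis-diol being blocked by a syn-axial clash of O8 with C14 and the C6 silyloxy group.

Step 16
Reactants: 23 10α-ethenyl-10β-methyl-5β-[3-(TBSO)prop-1-en-2-yl]-6β-(TESO)-7β-[(TESO)methyl]cyclohexane-8α,9α-diol
Product: 24 10α-ethenyl-7β-(hydroxymethyl)-10β-methyl-5β-[3-(TBSO)prop-1-en-2-yl]-6β-(TESO)cyclohexane-8α,9α-diol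
Conditions: PPTS (0.2 equiv), MeOH/CH2Cl2 (1:4), −10 → 0 °C
Reagents that add atoms: none
Why: Acid-catalysed methanolysis removes a primary triethylsilyl ether far faster than the hindered axial secondary one at C6 or the primary tert-butyldimethylsilyl ether at C15.

Step 17
Reactants: 24 10α-ethenyl-7β-(hydroxymethyl)-10β-methyl-5β-[3-(TBSO)prop-1-en-2-yl]-6β-(TESO)cyclohexane-8α,9α-diol
Product: 25 10α-ethenyl-7β-formyl-10β-methyl-5β-[3-(TBSO)prop-1-en-2-yl]-6β-(TESO)cyclohexane-8α,9α-diol
Conditions: TEMPO (0.1 equiv), PhI(OAc)2 (1.2 equiv), CH2Cl2, rt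
Reagents that add atoms: none
Why: Oxoammonium (TEMPO) oxidation is selective for the primary alcohol over the secondary cis-diol, giving the C11 aldehyde without oxidising or cleaving the C8/C9 glycol.

Step 18
Reactants: 25 10α-ethenyl-7β-formyl-10β-methyl-5β-[3-(TBSO)prop-1-en-2-yl]-6β-(TESO)cyclohexane-8α,9α-diol
Product: 26 10α-ethenyl-7β-ethynyl-10β-methyl-5β-[3-(TBSO)prop-1-en-2-yl]-6β-(TESO)cyclohexane-8α,9α-diol
Conditions: dimethyl (1-diazo-2-oxopropyl)phosphonate, K2CO3, MeOH, 0 °C → rt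
Reagents that add atoms: dimethyl (1-diazo-2-oxopropyl)phosphonate, COP(=O)(OC)C(=[N+]=[N-])C(C)=O
Why: Ohira–Bestmann (Seyferth–Gilbert) homologation turns the C11 aldehyde into the terminal alkyne, and because no ester is present and C7 already has its thermodynamically preferred equatorial configuration the carbonate/methanol medium should do no harm.

Step 19
Reactants: 26 10α-ethenyl-7β-ethynyl-10β-methyl-5β-[3-(TBSO)prop-1-en-2-yl]-6β-(TESO)cyclohexane-8α,9α-diol; 27 carbon monoxide
Product: 28 9α-hydroxy-6β-(TESO)-15-(TBSO)elema-1,3,11(13)-trien-12,8α-olide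
Conditions: PdCl2 (10 mol %), PPh3 (20 mol %), SnCl2 (10 mol %), CO (7 atm), MeCN, 70 °C
Reagents that add atoms: carbon monoxide (compound 27), [C-]#[O+]
Why: The C8 hydroxyl and CO form an alkoxycarbonyl complex of divalent palladium, the tethered alkyne inserts syn into the Pd–acyl bond to make C11–C12, and protonolysis of the resulting vinylpalladium by the acid set free in the alkoxycarbonylation releases the exocyclic methylene and the catalyst. The closest known reaction type is the PdCl2/SnCl2/phosphine cyclocarbonylation of trans-2-ethynylcycloalkanols and other homopropargylic alcohols to α-methylene-γ-butyrolactones. Ring B (O–C12–C11–C7–C8) closes in the 5-exo-dig mode, the acyl carbon bonding to the alkyne carbon attached to C7 while C13 stays outside the ring. No stereocentre is formed or touched, so the trans ring fusion is inherited from the diequatorial C8–O and C7–C11 bonds. Site selectivity among the oxygens is secured by the substrate: the axial C9 hydroxyl is trans-1,3 to the ethynyl group and cannot bridge to it, and the 6β-oxygen, also homopropargylic and cis to the alkyne, is capped as its triethylsilyl ether. Chemoselectivity for the alkyne over the two alkenes (C1=C2 and C3=C4) follows from the intramolecular five-membered insertion, and the near-neutral medium should leave both silyl ethers intact.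

Step 20
Reactants: 28 9α-hydroxy-6β-(TESO)-15-(TBSO)elema-1,3,11(13)-trien-12,8α-olide; 29 (2Z)-2-methylbut-2-enoic acid (angelic acid)
Product: 31 9α-[(2Z)-2-methylbut-2-enoyloxy]-6β-(TESO)-15-(TBSO)elema-1,3,11(13)-trien-12,8α-olide, via angelic 2,4,6-trichlorobenzoic anhydride 30 (not isolated)
Conditions: 29 (3 equiv), 2,4,6-trichlorobenzoyl chloride, Et3N, toluene, rt; then 28, toluene, 80 °C
Reagents that add atoms: angelic acid (compound 29), C/C=C(/C)C(=O)O
Why: Yamaguchi-type acylation by the preformed mixed anhydride, run without a nucleophilic amine catalyst, is an established way to angeloylate hindered secondary alcohols without (Z)→(E) isomerisation to the tiglate, and the C9 hydroxyl is the only free one.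

Step 21
Reactants: 31 9α-[(2Z)-2-methylbut-2-enoyloxy]-6β-(TESO)-15-(TBSO)elema-1,3,11(13)-trien-12,8α-olide
Product: 32 6β,15-dihydroxy-9α-[(2Z)-2-methylbut-2-enoyloxy]elema-1,3,11(13)-trien-12,8α-olide
Conditions: HF·pyridine, pyridine, THF, 0 °C → rt
Reagents that add atoms: none
Why: Buffered fluoride-mediated desilylation removes both silyl ethers under mildly acidic conditions that should not touch the angelate, the lactone or the exocyclic methylene.

Step 22
Reactants: 32 6β,15-dihydroxy-9α-[(2Z)-2-methylbut-2-enoyloxy]elema-1,3,11(13)-trien-12,8α-olide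
Product: 33 6β-hydroxy-9α-[(2Z)-2-methylbut-2-enoyloxy]-15-oxoelema-1,3,11(13)-trien-12,8α-olide
Conditions: MnO2 (activated, excess), CH2Cl2, rt
Reagents that add atoms: none
Why: Allylic oxidation with MnO2 converts only the primary allylic alcohol at C15 into the 2-substituted propenal and leaves the saturated secondary C6 hydroxyl alone.

Step 23
Reactants: 33 6β-hydroxy-9α-[(2Z)-2-methylbut-2-enoyloxy]-15-oxoelema-1,3,11(13)-trien-12,8α-olide
Product: 34 6β-acetoxy-9α-[(2Z)-2-methylbut-2-enoyloxy]-15-oxoelema-1,3,11(13)-trien-12,8α-olide (CNP0252310.1)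
Conditions: Ac2O, pyridine, DMAP (cat.), CH2Cl2, 0 °C → rt
Reagents that add atoms: acetic anhydride, CC(=O)OC(C)=O
Why: Acylation of the single remaining hydroxyl, axial at C6, with acetic anhydride under nucleophilic catalysis completes the target without disturbing any stereocentre.

Compound list
1 | 3-methylbut-2-en-1-yl acetate (prenyl acetate) | CC(C)=CCOC(C)=O | starting material
2 | (2E)-4-hydroxy-3-methylbut-2-en-1-yl acetate | CC(=O)OC/C=C(\C)CO | intermediate
3 | (2E)-4-acetoxy-2-methylbut-2-en-1-yl 2,2-dimethylpropanoate | CC(=O)OC/C=C(\C)COC(=O)C(C)(C)C | intermediate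
4 | (2E)-4-hydroxy-2-methylbut-2-en-1-yl 2,2-dimethylpropanoate | OC/C=C(\C)COC(=O)C(C)(C)C | intermediate
5 | 4-methoxy-2-methylidene-4-oxobutanoic acid (4-methyl hydrogen itaconate) | C=C(CC(=O)OC)C(=O)O | starting material
6 | isobutyl carbonic mixed anhydride of 5 | C=C(CC(=O)OC)C(=O)OC(=O)OCC(C)C | intermediate
7 | methyl 3-(hydroxymethyl)but-3-enoate | C=C(CO)CC(=O)OC | intermediate
8 | methyl 3-[(TBSO)methyl]but-3-enoate | C=C(CO[Si](C)(C)C(C)(C)C)CC(=O)OC | intermediate
9 | 3-[(TBSO)methyl]but-3-enoic acid | C=C(CO[Si](C)(C)C(C)(C)C)CC(=O)O | intermediate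
10 | (2E)-3-methyl-4-(PivO)but-2-en-1-yl 3-[(TBSO)methyl]but-3-enoate | C=C(CO[Si](C)(C)C(C)(C)C)CC(=O)OC/C=C(\C)COC(=O)C(C)(C)C | intermediate
11 | E(O)-boron ketene acetal of 10 carrying the (4R,5R)-1,3-bis{[3,5-bis(trifluoromethyl)phenyl]sulfonyl}-4,5-diphenyl-1,3,2-diazaborolidin-2-yl group on oxygen | C=C(CO[Si](C)(C)C(C)(C)C)/C=C(/OB1N(S(=O)(=O)c2cc(cc(c2)C(F)(F)F)C(F)(F)F)[C@H](c2ccccc2)[C@@H](c2ccccc2)N1S(=O)(=O)c1cc(cc(c1)C(F)(F)F)C(F)(F)F)OC/C=C(\C)COC(=O)C(C)(C)C | intermediate
12 | (2S,3S)-2-[3-(TBSO)prop-1-en-2-yl]-3-methyl-3-[(PivO)methyl]pent-4-enoic acid (C5 and C10 set) | C=C[C@](C)(COC(=O)C(C)(C)C)[C@@H](C(=O)O)C(=C)CO[Si](C)(C)C(C)(C)C | intermediate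
13 | potassium 3-methoxy-3-oxopropanoate (potassium methyl malonate) | COC(=O)CC(=O)[O-].[K+] | starting material
14 | acyl imidazolide of 12 | C=C[C@](C)(COC(=O)C(C)(C)C)[C@@H](C(=O)n1ccnc1)C(=C)CO[Si](C)(C)C(C)(C)C | intermediate
15 | acylmalonic half-ester (2-acyl-3-methoxy-3-oxopropanoic acid from 14 and 13) | C=C[C@](C)(COC(=O)C(C)(C)C)[C@@H](C(=O)C(C(=O)O)C(=O)OC)C(=C)CO[Si](C)(C)C(C)(C)C | intermediate
16 | methyl (4S,5S)-4-[3-(TBSO)prop-1-en-2-yl]-5-methyl-3-oxo-5-[(PivO)methyl]hept-6-enoate | C=C[C@](C)(COC(=O)C(C)(C)C)[C@@H](C(=O)CC(=O)OC)C(=C)CO[Si](C)(C)C(C)(C)C | intermediate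
17 | methyl (3R,4S,5S)-3-hydroxy-4-[3-(TBSO)prop-1-en-2-yl]-5-methyl-5-[(PivO)methyl]hept-6-enoate | C=C[C@](C)(COC(=O)C(C)(C)C)[C@@H]([C@H](O)CC(=O)OC)C(=C)CO[Si](C)(C)C(C)(C)C | intermediate
18 | dilithium alkoxide enolate of 17 | C=C[C@](C)(COC(=O)C(C)(C)C)[C@@H]([C@H]([O-])C=C([O-])OC)C(=C)CO[Si](C)(C)C(C)(C)C.[Li+].[Li+] | intermediate
19 | methyl (2S,3S,4S,5S)-3-hydroxy-2-(hydroxymethyl)-4-[3-(TBSO)prop-1-en-2-yl]-5-methyl-5-[(PivO)methyl]hept-6-enoate | C=C[C@](C)(COC(=O)C(C)(C)C)[C@@H]([C@H](O)[C@H](CO)C(=O)OC)C(=C)CO[Si](C)(C)C(C)(C)C | intermediate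
20 | methyl (2S,3S,4S,5S)-3-(TESO)-2-[(TESO)methyl]-4-[3-(TBSO)prop-1-en-2-yl]-5-methyl-5-[(PivO)methyl]hept-6-enoate | C=C[C@](C)(COC(=O)C(C)(C)C)[C@@H]([C@H](O[Si](CC)(CC)CC)[C@H](CO[Si](CC)(CC)CC)C(=O)OC)C(=C)CO[Si](C)(C)C(C)(C)C | intermediate
21 | (2S,3S,4S,5S)-5-(hydroxymethyl)-5-methyl-3-(TESO)-2-[(TESO)methyl]-4-[3-(TBSO)prop-1-en-2-yl]hept-6-en-1-ol | C=C[C@](C)(CO)[C@@H]([C@H](O[Si](CC)(CC)CC)[C@H](CO[Si](CC)(CC)CC)CO)C(=C)CO[Si](C)(C)C(C)(C)C | intermediate
22 | (2S,3S,4S,5S)-2-ethenyl-2-methyl-4-(TESO)-5-[(TESO)methyl]-3-[3-(TBSO)prop-1-en-2-yl]hexanedial | C=C[C@](C)(C=O)[C@@H]([C@H](O[Si](CC)(CC)CC)[C@H](CO[Si](CC)(CC)CC)C=O)C(=C)CO[Si](C)(C)C(C)(C)C | intermediate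
23 | 10α-ethenyl-10β-methyl-5β-[3-(TBSO)prop-1-en-2-yl]-6β-(TESO)-7β-[(TESO)methyl]cyclohexane-8α,9α-diol (ring A, elemane locants) | C=C[C@]1(C)[C@H](O)[C@H](O)[C@@H](CO[Si](CC)(CC)CC)[C@@H](O[Si](CC)(CC)CC)[C@H]1C(=C)CO[Si](C)(C)C(C)(C)C | intermediate
24 | 10α-ethenyl-7β-(hydroxymethyl)-10β-methyl-5β-[3-(TBSO)prop-1-en-2-yl]-6β-(TESO)cyclohexane-8α,9α-diol | C=C[C@]1(C)[C@H](O)[C@H](O)[C@@H](CO)[C@@H](O[Si](CC)(CC)CC)[C@H]1C(=C)CO[Si](C)(C)C(C)(C)C | intermediate
25 | 10α-ethenyl-7β-formyl-10β-methyl-5β-[3-(TBSO)prop-1-en-2-yl]-6β-(TESO)cyclohexane-8α,9α-diol | C=C[C@]1(C)[C@H](O)[C@H](O)[C@@H](C=O)[C@@H](O[Si](CC)(CC)CC)[C@H]1C(=C)CO[Si](C)(C)C(C)(C)C | intermediate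
26 | 10α-ethenyl-7β-ethynyl-10β-methyl-5β-[3-(TBSO)prop-1-en-2-yl]-6β-(TESO)cyclohexane-8α,9α-diol (trans-C7-ethynyl C8-alcohol, key-step precursor) | C=C[C@]1(C)[C@H](O)[C@H](O)[C@@H](C#C)[C@@H](O[Si](CC)(CC)CC)[C@H]1C(=C)CO[Si](C)(C)C(C)(C)C | intermediate
27 | carbon monoxide | [C-]#[O+] | starting material
28 | 9α-hydroxy-6β-(TESO)-15-(TBSO)elema-1,3,11(13)-trien-12,8α-olide (trans-fused α-methylene-γ-butyrolactone, H-7α, H-8β) | C=C[C@]1(C)[C@H](O)[C@@H]2OC(=O)C(=C)[C@H]2[C@@H](O[Si](CC)(CC)CC)[C@H]1C(=C)CO[Si](C)(C)C(C)(C)C | intermediate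
29 | (2Z)-2-methylbut-2-enoic acid (angelic acid) | C/C=C(/C)C(=O)O | starting material
30 | (2Z)-2-methylbut-2-enoic 2,4,6-trichlorobenzoic anhydride | C/C=C(/C)C(=O)OC(=O)c1c(Cl)cc(Cl)cc1Cl | intermediate
31 | 9α-[(2Z)-2-methylbut-2-enoyloxy]-6β-(TESO)-15-(TBSO)elema-1,3,11(13)-trien-12,8α-olide | C=C[C@]1(C)[C@H](OC(=O)/C(C)=C\C)[C@@H]2OC(=O)C(=C)[C@H]2[C@@H](O[Si](CC)(CC)CC)[C@H]1C(=C)CO[Si](C)(C)C(C)(C)C | intermediate
32 | 6β,15-dihydroxy-9α-[(2Z)-2-methylbut-2-enoyloxy]elema-1,3,11(13)-trien-12,8α-olide | C=C[C@]1(C)[C@H](OC(=O)/C(C)=C\C)[C@@H]2OC(=O)C(=C)[C@H]2[C@@H](O)[C@H]1C(=C)CO | intermediate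
33 | 6β-hydroxy-9α-[(2Z)-2-methylbut-2-enoyloxy]-15-oxoelema-1,3,11(13)-trien-12,8α-olide | C=C[C@]1(C)[C@H](OC(=O)/C(C)=C\C)[C@@H]2OC(=O)C(=C)[C@H]2[C@@H](O)[C@H]1C(=C)C=O | intermediate
34 | 6β-acetoxy-9α-[(2Z)-2-methylbut-2-enoyloxy]-15-oxoelema-1,3,11(13)-trien-12,8α-olide, (5R,6S,7S,8R,9S,10S), CNP0252310.1 | C=C[C@]1(C)[C@H](OC(=O)/C(C)=C\C)[C@@H]2OC(=O)C(=C)[C@H]2[C@@H](OC(C)=O)[C@H]1C(=C)C=O | target

Total step count: 23.
Longest linear sequence: 20 steps (steps 1–3 and 7–23 from 1; the branch from 5 through steps 4–6 and 7–23 is equally long).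

Steps most likely to fail

The first is step 19. The catalyst may be tied up by the free cis-diol, or the Lewis-acidic tin co-catalyst may strip a silyl ether at 70 °C, so that carbonylation stalls or the freed O6 competes for the alkyne. The fallback sets out from 26 and builds the lactone in stages. An α-selective hydrostannation (Bu3SnH, catalytic Mo(CO)3(CNtBu)3, THF, 55 °C) should give the 2-(tributylstannyl)alkene F1. Iododestannylation (I2, CH2Cl2, 0 °C) then gives the 2-iodoalkene F2. Carbonylative lactonisation under zerovalent palladium (Pd(PPh3)4, CO at 1 atm, Et3N, MeCN, 60 °C) proceeds by oxidative addition, CO insertion and capture of the acylpalladium by the C8 hydroxyl, and rejoins the route at 28.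

The second is step 8. Enantiofacial control or E/Z control of the boron dienolate may be poor on an ester that also carries a pivalate and an allylic silyl ether, or the boron Lewis acid may cleave that ether. The fallback sets out from 10 and separates stereocontrol from the rearrangement. A classical Ireland–Claisen sequence (LiN(iPr)2, THF, −78 °C; Me3SiCl, Et3N; −78 °C → rt) forms the E(O)-trimethylsilyl ketene acetal F3. F3 rearranges through the same chair to the racemic trimethylsilyl ester F4, and dilute acid gives 12 together with its (2R,3R)-enantiomer F5. The racemate is resolved by crystallising the 1-phenylethylammonium salt F6 of 12, using the enantiomer of the amine that gives the less soluble salt with the (2S,3S) acid, and acidification returns 12.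

The third is step 20. Acylation of the axial, neopentyl-type C9 hydroxyl by an α-branched unsaturated acyl donor may be slow, and forcing it invites (Z)→(E) isomerisation of the donor. The fallback sets out from 28 and makes the (Z)-alkene after the ester bond. Steglich esterification with 2-[bis(2,2,2-trifluoroethoxy)phosphoryl]propanoic acid (DCC, catalytic DMAP, CH2Cl2), a saturated donor that cannot isomerise, gives the phosphonate ester F7. A Still–Gennari olefination (KN(SiMe3)2, 18-crown-6, THF, −78 °C, then acetaldehyde) should then deliver the (Z)-2-methylbut-2-enoate and rejoin the route at 31.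

Further compounds
F1 | step 19 | 10α-ethenyl-10β-methyl-7β-[1-(tributylstannyl)ethenyl]-5β-[3-(TBSO)prop-1-en-2-yl]-6β-(TESO)cyclohexane-8α,9α-diol | C=C[C@]1(C)[C@H](O)[C@H](O)[C@@H](C(=C)[Sn](CCCC)(CCCC)CCCC)[C@@H](O[Si](CC)(CC)CC)[C@H]1C(=C)CO[Si](C)(C)C(C)(C)C
F2 | step 19 | 10α-ethenyl-7β-(1-iodoethenyl)-10β-methyl-5β-[3-(TBSO)prop-1-en-2-yl]-6β-(TESO)cyclohexane-8α,9α-diol | C=C[C@]1(C)[C@H](O)[C@H](O)[C@@H](C(=C)I)[C@@H](O[Si](CC)(CC)CC)[C@H]1C(=C)CO[Si](C)(C)C(C)(C)C
F3 | step 8 | E(O)-trimethylsilyl ketene acetal of 10 | C=C(CO[Si](C)(C)C(C)(C)C)/C=C(/O[Si](C)(C)C)OC/C=C(\C)COC(=O)C(C)(C)C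
F4 | step 8 | trimethylsilyl ester of racemic 12 (drawn as the 2S,3S enantiomer) | C=C[C@](C)(COC(=O)C(C)(C)C)[C@@H](C(=O)O[Si](C)(C)C)C(=C)CO[Si](C)(C)C(C)(C)C
F5 | step 8 | (2R,3R)-2-[3-(TBSO)prop-1-en-2-yl]-3-methyl-3-[(PivO)methyl]pent-4-enoic acid (enantiomer of 12) | C=C[C@@](C)(COC(=O)C(C)(C)C)[C@H](C(=O)O)C(=C)CO[Si](C)(C)C(C)(C)C
F6 | step 8 | 1-phenylethylammonium salt of 12 (the SMILES omits the configuration of the amine) | C=C[C@](C)(COC(=O)C(C)(C)C)[C@@H](C(=O)[O-])C(=C)CO[Si](C)(C)C(C)(C)C.CC([NH3+])c1ccccc1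
F7 | step 20 | 9α-{2-[bis(2,2,2-trifluoroethoxy)phosphoryl]propanoyloxy}-6β-(TESO)-15-(TBSO)elema-1,3,11(13)-trien-12,8α-olide | C=C[C@]1(C)[C@H](OC(=O)C(C)P(=O)(OCC(F)(F)F)OCC(F)(F)F)[C@@H]2OC(=O)C(=C)[C@H]2[C@@H](O[Si](CC)(CC)CC)[C@H]1C(=C)CO[Si](C)(C)C(C)(C)C
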